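Add starting material and intermediate A into one pool, as a fraction of the charge, and ask how fast that pool empties.

| setting | alpha | eta | delta | Thursday's | Tuesday's | Monday's |
|---|---|---|---|---|---|---|
| starting material | 0.20 M | 0.20 M | 0.10 M | 0.20 M | 0.20 M | 0.20 M |
| reagent | 1 equiv | 4 equiv | 2 equiv | 2.00 equiv | 2.00 equiv | 2.00 equiv |
| remark | run made earlier | run made earlier | run made earlier |  |  |  |
| time |  |  |  | 10 min | 25 min | 62 min |

| run | time / min | intermediate A / % | starting material / % | target / % | over-reaction product / % |
|---|---|---|---|---|---|
| alpha | 1.50 | 31 | 61 | 8 | 0 |
| alpha | 3.00 | 29 | 60 | 9 | 0 |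
| alpha | 5.00 | 23 | 53 | 15 | 5 |
| alpha | 6.00 | 21 | 53 | 16 | 7 |
| alpha | 8.00 | 18 | 49 | 20 | 16 |
| alpha | 10.0 | 16 | 45 | 21 | 18 |
| eta | 0.667 | 63 | 35 | 1 | 1 |
| eta | 2.00 | 68 | 29 | 8 | 2 |
| eta | 4.00 | 59 | 31 | 4 | 2 |
| eta | 5.00 | 58 | 31 | 7 | 3 |
| eta | 8.00 | 52 | 29 | 10 | 6 |
| eta | 10.0 | 47 | 30 | 12 | 9 |
| delta | 2.00 | 34 | 57 | 9 | 0 |
| delta | 4.00 | 28 | 51 | 13 | 4 |
| delta | 6.00 | 26 | 49 | 15 | 11 |
| delta | 8.00 | 20 | 48 | 20 | 13 |
| delta | 10.0 | 18 | 45 | 19 | 16 |

(readings scatter by 1.5 percentage points)



- which of these there is most of at the end, counted by the starting material in it, Thursday's (target / over-reaction product / starting material / intermediate A)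
- which of these there is most of at the end, counted by the starting material in it, Tuesday's (target / over-reaction product / starting material / intermediate A)
- which of these there is most of at the end, counted by the starting material in it, Monday's (target / over-reaction product / starting material / intermediate A)
- amount of the one of these that there is most of at the end, in percent of the starting material charged, Thursday's
- amount of the one of these that there is most of at the end, in percent of the starting material charged, Tuesday's
- amount of the one of these that there is most of at the end, in percent of the starting material charged, Monday's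

I check each number in turn by how far the outcome moves if it is off. The split of the pool between its two forms does not enter my balance for over-reaction product; I need it to rank starting material against intermediate A in Thursday's flask. Target enters that balance point for point, and its last readings run from 12% in eta to 21% in alpha. A slip of 10 percent in the emptying time moves the pool by at most 3.7 percentage points, and that happens when the elapsed time equals the emptying time.

That time goes into the pool of each asked flask, so I reckon it first. I treat the pool as a pseudo-first-order drain. Alpha and eta share 0.20 M, and 2.00 equiv lies halfway between their 1 equiv and 4 equiv on a logarithmic scale, so I average their constants.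

alpha: pool 61.0%, constant 0.0494 min⁻¹

eta: pool 77.0%, constant 0.0261 min⁻¹

drain time: 26.5 min

This is the drain time, in which the pool falls to 36.8% of itself. Tuesday's 25 min lies next to it. For Thursday's I also average, over the last readings of alpha and eta, the free share of the pool, 56.4%, and target, 16.5%. I hold that target on Tuesday's, then keep Tuesday's ratio of target to pool on Monday's.

Thursday's: pool 68.5%, starting material 38.6%, intermediate A 29.9%, over-reaction product 15.0%

Tuesday's: pool 38.9%, over-reaction product 44.6%

Monday's: pool 9.61%, over-reaction product 86.3%

The forecast, whose figures are not mine, gives Thursday's starting material at 40%, Tuesday's over-reaction product at 44% and Monday's over-reaction product at 90%, and it says “A looks like an off-path reservoir”.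

Most stands as starting material at 38.2% in Thursday's flask, over-reaction product at 47.1% in Tuesday's and over-reaction product at 87.3% in Monday's.

    intermediate B → target (k = 0.0390 s⁻¹)
    target → over-reaction product (k = 0.00220 s⁻¹)
    reagent + intermediate B → side product (k = 0.00470 M⁻¹ s⁻¹)
    reagent ⇌ dormant form (K = 1.50, k = 0.00150 s⁻¹)
    starting material → intermediate B (k = 0.00120 s⁻¹)
    starting material + reagent ⇌ intermediate A (K = 3.90 M⁻¹, k = 0.0600 M⁻¹ s⁻¹)

Outside my balance, Tuesday's flask holds side product at 1.49% and intermediate B at 0.667%. Its pool stands at 35.8%, which read back gives a drain time of 24.3 min against my 26.5 min. The neighbour of Thursday's flask with 3.40 equiv of reagent keeps a pool of 75.0% at 10.0 min, so its drain time is 34.8 min, longer than 26.5 min.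

The runs were computed with made-up constants, and the scatter is random.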